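The target is divided at the exocyclic alkene C1=CH–C5′ into a bromo-alkyne that becomes the indane and a dihydrobenzofuran boronate; a carbopalladation–Suzuki cascade joins them. Everything rests on reading the dihydrobenzofuran ring (O1′, C2′, C3′, C3a′, C7a′), with its 2′-aryl group and the carbon substituent on C3′, as a ring-contracted flavanone. In one operation an iodine-mediated oxidation shifts arene carbon C4a of the chromanone from C4 to C3, which closes the five-membered ring, keeps the C2 stereocentre and leaves C4 as a trans ester, the handle for a later decarboxylative arylation. The precursor is the (S)-6-chloro-4′-methoxyflavanone, made by asymmetric conjugate addition to 6-chlorochromone.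

Key step: step 2

Assumption: each chiral catalyst is named as the enantiomer that the accepted model of its reaction predicts for the configuration needed; the antipode of each is equally available and would be used if the sense of induction on these substrates were the opposite.
Assumption: 2-bromo-4,6-dimethoxybenzaldehyde (12) is treated as a purchasable compound.
Numbering: primed locants belong to the dihydrobenzofuran, unprimed ones to the indane; 3 and 4 carry flavanone numbering.

Step 1
Reactants: 1 6-chloro-4H-chromen-4-one; 2 (4-methoxyphenyl)boronic acid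
Product: 3 (2S)-6-chloro-2-(4-methoxyphenyl)-2,3-dihydro-4H-chromen-4-one
Conditions: Pd(OCOCF3)2 (5 mol%), (R)-4-tert-butyl-2-(pyridin-2-yl)-4,5-dihydrooxazole (6 mol%), NH4PF6 (30 mol%), H2O (5 equiv), ClCH2CH2Cl, 60 °C
Reagents that add atoms: none
Why: Asymmetric conjugate addition of an arylboronic acid to a chromone under cationic divalent palladium–pyridine-oxazoline catalysis, a known reaction of chromones: the aryl–palladium species inserts the C2=C3 bond on the enone face left open by the tert-butyl group of the ligand, which sets C2 as S, and water protonates the palladium enolate before β-hydride elimination can give the flavone.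

Step 2
Reactants: 3 (2S)-6-chloro-2-(4-methoxyphenyl)-2,3-dihydro-4H-chromen-4-one
Product: 5 methyl (2S,3S)-5-chloro-2-(4-methoxyphenyl)-2,3-dihydro-1-benzofuran-3-carboxylate, via enol ether 4 (not isolated)
Conditions: HC(OMe)3 (solvent), H2SO4 (0.5 equiv), 0 °C, 30 min; then PhI(OAc)2 (1.2 equiv), 0 → 25 °C; aqueous NaHCO3 work-up
Reagents that add atoms: trimethyl orthoformate, COC(OC)OC
Why: Acid and orthoformate turn the ketone into enol ether 4, whose C3 is attacked by the trivalent iodine electrophile on the face anti to the equatorial C2 aryl group while methanol adds at C4. In this adduct the equatorial C3–I bond is antiperiplanar to the C4–C4a bond, so arene carbon C4a, activated by the ortho ring oxygen O1, moves from C4 to C3 as iodobenzene leaves, and C4 remains as a dimethoxycarbenium ion that gives the methyl ester on work-up. The closest known reaction type is the hypervalent-iodine oxidative ring contraction of flavanones to methyl trans-2-aryl-2,3-dihydrobenzofuran-3-carboxylates, a semipinacol-type 1,2-aryl shift. The ring O1′–C2′–C3′–C3a′–C7a′ is closed by ring contraction and not by cyclisation of a chain: C4a attacks C3 in a 3-exo-tet sense through a phenonium-like bridged transition state as the C4–C4a bond breaks. The new centre C3′ is controlled by the resident C2 centre, since anti iodination followed by migration with inversion puts the ester trans to the 2′-aryl group (also the more stable arrangement), and C2 itself is not touched. The step needs ring contraction to win over the 2,3-shift of the anisyl group (isoflavone), over elimination to the flavone and over acid-induced opening of the pyranone (racemisation); complete formation of 4 at 0 °C before the oxidant is added, water-free orthoformate as solvent, and the chair with equatorial aryl and iodine, in which only C4a is aligned to migrate, are what should secure it.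

Step 3
Reactants: 5 methyl (2S,3S)-5-chloro-2-(4-methoxyphenyl)-2,3-dihydro-1-benzofuran-3-carboxylate
Product: 6 (2S,3S)-5-chloro-2-(4-methoxyphenyl)-2,3-dihydro-1-benzofuran-3-carboxylic acid
Conditions: LiOH·H2O (3 equiv), THF/H2O (3:1), 0 → 25 °C; then 1 M HCl
Reagents that add atoms: lithium hydroxide, [Li+].[OH-]
Why: Saponification of the methyl ester at low temperature, where addition of hydroxide to the ester carbonyl is faster than deprotonation at C3′ and opening of the benzylic ether, so C2′ is kept; the configuration at C3′ is erased in the next step in any case.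

Step 4
Reactants: 6 (2S,3S)-5-chloro-2-(4-methoxyphenyl)-2,3-dihydro-1-benzofuran-3-carboxylic acid; 7 1-bromo-3,5-dimethoxybenzene
Product: 10 (2S,3S)-5-chloro-3-(3,5-dimethoxyphenyl)-2-(4-methoxyphenyl)-2,3-dihydro-1-benzofuran, via N-hydroxyphthalimide ester 8 (not isolated), via arylzinc chloride 9 (not isolated)
Conditions: N-hydroxyphthalimide (1.1 equiv), DIC (1.1 equiv), CH2Cl2, 25 °C; separately 7, Mg, LiCl, THF, 25 °C, then ZnCl2; the two combined with NiCl2·glyme (20 mol%), 4,4′-di-tert-butyl-2,2′-bipyridine (40 mol%), THF/DMF, 25 °C; 1 M HCl work-up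
Reagents that add atoms: none
Why: One-pot carbodiimide esterification to the redox-active ester 8 followed by nickel-catalysed decarboxylative Negishi-type arylation: electron transfer from an aryl–nickel species to 8 releases CO2 and phthalimide anion, and the planar benzylic C3′ radical is arylated through nickel on the face anti to the 2′-aryl group, so that C2′ sets the new C3′ centre trans (S), while ring opening of the radical is disfavoured because the C2′–O1′ bond lies close to the nodal plane of the radical orbital and the aryl chloride is inert to the nickel–bipyridine catalyst at 25 °C.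

Step 5
Reactants: 10 (2S,3S)-5-chloro-3-(3,5-dimethoxyphenyl)-2-(4-methoxyphenyl)-2,3-dihydro-1-benzofuran
Product: 11 2-[(2S,3S)-3-(3,5-dimethoxyphenyl)-2-(4-methoxyphenyl)-2,3-dihydro-1-benzofuran-5-yl]-4,4,5,5-tetramethyl-1,3,2-dioxaborolane
Conditions: B2pin2 (1.5 equiv), Pd2(dba)3 (2 mol%), XPhos (8 mol%), KOAc (3 equiv), 1,4-dioxane, 100 °C
Reagents that add atoms: bis(pinacolato)diboron, CC1(C)OB(OC1(C)C)B1OC(C)(C)C(C)(C)O1
Why: Miyaura borylation of an aryl chloride: zerovalent palladium with the bulky biaryl phosphine XPhos inserts into the C5′–Cl bond, acetate-assisted transmetalation with B2pin2 and reductive elimination give the pinacol boronate, and no stereocentre is involved.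

Step 6
Reactants: 12 2-bromo-4,6-dimethoxybenzaldehyde
Product: 13 (2E)-3-(2-bromo-4,6-dimethoxyphenyl)prop-2-enal
Conditions: Ph3P=CHCHO (1.3 equiv), toluene, 90 °C
Reagents that add atoms: (triphenylphosphoranylidene)acetaldehyde, O=CC=P(c1ccccc1)(c1ccccc1)c1ccccc1
Why: Wittig olefination with a formyl-stabilised ylide, which gives the E enal; only a small excess of ylide is used so that the product aldehyde is not homologated a second time.

Step 7
Reactants: 13 (2E)-3-(2-bromo-4,6-dimethoxyphenyl)prop-2-enal; 2 (4-methoxyphenyl)boronic acid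
Product: 14 (3R)-3-(2-bromo-4,6-dimethoxyphenyl)-3-(4-methoxyphenyl)propanal
Conditions: [RhCl(C2H4)2]2 (2.5 mol%), (1S,4S)-2,5-diphenylbicyclo[2.2.2]octa-2,5-diene (5.5 mol%), KOH (10 mol%), 1,4-dioxane/H2O (10:1), 30 °C
Reagents that add atoms: none
Why: Hayashi–Miyaura asymmetric 1,4-addition of an arylboronic acid to an enal with a chiral diene–rhodium catalyst (monovalent rhodium): the aryl–rhodium species adds to the β-carbon on the enantioface selected by the C2-symmetric diene, which sets C3 as R, water regenerates the hydroxo–rhodium species, and the aryl bromide does not react with rhodium under these conditions.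

Step 8
Reactants: 15 2-(diacetoxyiodo)-1,3,5-trimethylbenzene; 16 (3,5-dimethoxyphenyl)boronic acid
Product: 17 (3,5-dimethoxyphenyl)(2,4,6-trimethylphenyl)iodonium tetrafluoroborate
Conditions: BF3·OEt2 (promoter, 1.1 equiv), CH2Cl2, −30 → 25 °C; then saturated aqueous NaBF4
Reagents that add atoms: sodium tetrafluoroborate, [Na+].F[B-](F)(F)F
Why: Aryl transfer from boron to trivalent iodine (ligand exchange at the iodane activated by BF3, then ipso substitution at the carbon–boron bond), the standard regiospecific route to unsymmetrical diaryliodonium salts; mesityl is built in as the ligand that is not transferred later.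

Step 9
Reactants: 14 (3R)-3-(2-bromo-4,6-dimethoxyphenyl)-3-(4-methoxyphenyl)propanal; 17 (3,5-dimethoxyphenyl)(2,4,6-trimethylphenyl)iodonium tetrafluoroborate
Product: 18 (2R,3R)-3-(2-bromo-4,6-dimethoxyphenyl)-2-(3,5-dimethoxyphenyl)-3-(4-methoxyphenyl)propanal
Conditions: CuBr (10 mol%), (2S,5S)-5-benzyl-2-tert-butyl-3-methylimidazolidin-4-one·CCl3CO2H (20 mol%), NaHCO3 (1.2 equiv), toluene/Et2O (2:1), 23 °C
Reagents that add atoms: none
Why: Enantioselective α-arylation of an aldehyde by combined enamine and copper catalysis: monovalent copper and 17 give an electrophilic aryl–copper species (trivalent copper) that arylates the E enamine on the face not shielded by the benzyl group of the imidazolidinone, which sets C2 as R under catalyst control next to the resident C3 centre, the hindered mesityl group stays on iodine, and the bicarbonate-buffered medium does not epimerise the α-aryl aldehyde.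

Step 10
Reactants: 18 (2R,3R)-3-(2-bromo-4,6-dimethoxyphenyl)-2-(3,5-dimethoxyphenyl)-3-(4-methoxyphenyl)propanal
Product: 19 1-bromo-2-[(1R,2S)-2-(3,5-dimethoxyphenyl)-1-(4-methoxyphenyl)but-3-yn-1-yl]-3,5-dimethoxybenzene
Conditions: Me3SiCHN2 (1.3 equiv), n-BuLi (1.25 equiv), THF, −78 °C; then 18, −78 → 0 °C; H2O
Reagents that add atoms: (trimethylsilyl)diazomethane, C[Si](C)(C)C=[N+]=[N-]
Why: Colvin rearrangement: the lithiated diazomethane adds to the aldehyde at −78 °C faster than it enolises it, Peterson-type loss of lithium trimethylsilanolate, loss of N2 and a 1,2-hydride shift in the alkylidene carbene give the terminal alkyne with the former α-centre unchanged in space (the descriptor becomes S only because the priorities change), and the aryl bromide does not exchange with this reagent.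

Step 11
Reactants: 19 1-bromo-2-[(1R,2S)-2-(3,5-dimethoxyphenyl)-1-(4-methoxyphenyl)but-3-yn-1-yl]-3,5-dimethoxybenzene; 11 2-[(2S,3S)-3-(3,5-dimethoxyphenyl)-2-(4-methoxyphenyl)-2,3-dihydro-1-benzofuran-5-yl]-4,4,5,5-tetramethyl-1,3,2-dioxaborolane
Product: 20 (2S,3S)-3-(3,5-dimethoxyphenyl)-5-{(Z)-[(2R,3R)-2-(3,5-dimethoxyphenyl)-4,6-dimethoxy-3-(4-methoxyphenyl)-2,3-dihydro-1H-inden-1-ylidene]methyl}-2-(4-methoxyphenyl)-2,3-dihydro-1-benzofuran
Conditions: Pd(OAc)2 (5 mol%), SPhos (10 mol%), K3PO4 (3 equiv), THF/H2O (10:1), 60 °C
Reagents that add atoms: none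
Why: Carbopalladation–Suzuki cascade: oxidative addition of zerovalent palladium to the aryl bromide, syn 5-exo-dig insertion of the tethered alkyne (which closes the five-membered ring of the indane through the C7a–C1 bond) and coupling of the resulting alkenylpalladium with 11 with retention put the dihydrobenzofuran aryl group cis to C7a, which is the Z alkene of the target, while no stereocentre is formed or touched and the intramolecular insertion outruns direct biaryl coupling.

Step 12
Reactants: 20 (2S,3S)-3-(3,5-dimethoxyphenyl)-5-{(Z)-[(2R,3R)-2-(3,5-dimethoxyphenyl)-4,6-dimethoxy-3-(4-methoxyphenyl)-2,3-dihydro-1H-inden-1-ylidene]methyl}-2-(4-methoxyphenyl)-2,3-dihydro-1-benzofuran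
Product: 21 (1Z,2R,3R)-2-(3,5-dihydroxyphenyl)-1-{[(2S,3S)-3-(3,5-dihydroxyphenyl)-2-(4-hydroxyphenyl)-2,3-dihydro-1-benzofuran-5-yl]methylidene}-3-(4-hydroxyphenyl)-2,3-dihydro-1H-indene-4,6-diol
Conditions: BBr3 (24 equiv), CH2Cl2, −78 → 20 °C; then ice/H2O
Reagents that add atoms: none
Why: Exhaustive O-demethylation of aryl methyl ethers with BBr3 (ether–borane adduct, then attack of bromide at methyl), the usual last step for permethylated stilbene oligomers; every oxygen is tied up as an electron-poor aryloxyborane during the reaction, which should protect the benzylic ether C2′–O1′ and the exocyclic alkene from acid until the cold aqueous quench, so the four stereocentres and the Z geometry should be carried through.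

Compound list
1 | 6-chloro-4H-chromen-4-one (6-chlorochromone) | O=c1ccoc2ccc(Cl)cc12 | starting material
2 | (4-methoxyphenyl)boronic acid | COc1ccc(B(O)O)cc1 | starting material
3 | (2S)-6-chloro-2-(4-methoxyphenyl)-2,3-dihydro-4H-chromen-4-one | O=C1C[C@@H](c2ccc(OC)cc2)Oc2ccc(Cl)cc12 | intermediate
4 | (2S)-6-chloro-4-methoxy-2-(4-methoxyphenyl)-2H-chromene | COC1=C[C@@H](c2ccc(OC)cc2)Oc2ccc(Cl)cc12 | intermediate
5 | methyl (2S,3S)-5-chloro-2-(4-methoxyphenyl)-2,3-dihydro-1-benzofuran-3-carboxylate (trans) | Clc1ccc2c(c1)[C@H](C(=O)OC)[C@@H](c1ccc(OC)cc1)O2 | intermediate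
6 | (2S,3S)-5-chloro-2-(4-methoxyphenyl)-2,3-dihydro-1-benzofuran-3-carboxylic acid | Clc1ccc2c(c1)[C@H](C(=O)O)[C@@H](c1ccc(OC)cc1)O2 | intermediate
7 | 1-bromo-3,5-dimethoxybenzene | COc1cc(Br)cc(OC)c1 | starting material
8 | 1,3-dioxoisoindolin-2-yl (2S,3S)-5-chloro-2-(4-methoxyphenyl)-2,3-dihydro-1-benzofuran-3-carboxylate | Clc1ccc2c(c1)[C@H](C(=O)ON1C(=O)c3ccccc3C1=O)[C@@H](c1ccc(OC)cc1)O2 | intermediate
9 | (3,5-dimethoxyphenyl)zinc chloride | COc1cc([Zn]Cl)cc(OC)c1 | intermediate
10 | (2S,3S)-5-chloro-3-(3,5-dimethoxyphenyl)-2-(4-methoxyphenyl)-2,3-dihydro-1-benzofuran (trans) | Clc1ccc2c(c1)[C@H](c1cc(OC)cc(OC)c1)[C@@H](c1ccc(OC)cc1)O2 | intermediate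
11 | 2-[(2S,3S)-3-(3,5-dimethoxyphenyl)-2-(4-methoxyphenyl)-2,3-dihydro-1-benzofuran-5-yl]-4,4,5,5-tetramethyl-1,3,2-dioxaborolane | CC1(C)OB(OC1(C)C)c1ccc2c(c1)[C@H](c1cc(OC)cc(OC)c1)[C@@H](c1ccc(OC)cc1)O2 | intermediate
12 | 2-bromo-4,6-dimethoxybenzaldehyde | COc1cc(Br)c(C=O)c(OC)c1 | starting material
13 | (2E)-3-(2-bromo-4,6-dimethoxyphenyl)prop-2-enal | COc1cc(Br)c(/C=C/C=O)c(OC)c1 | intermediate
14 | (3R)-3-(2-bromo-4,6-dimethoxyphenyl)-3-(4-methoxyphenyl)propanal | COc1ccc([C@H](c2c(OC)cc(OC)cc2Br)CC=O)cc1 | intermediate
15 | 2-(diacetoxyiodo)-1,3,5-trimethylbenzene (iodomesitylene diacetate) | CC(=O)OI(OC(C)=O)c1c(C)cc(C)cc1C | starting material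
16 | (3,5-dimethoxyphenyl)boronic acid | COc1cc(cc(OC)c1)B(O)O | starting material
17 | (3,5-dimethoxyphenyl)(2,4,6-trimethylphenyl)iodonium tetrafluoroborate | COc1cc(cc(OC)c1)[I+]c1c(C)cc(C)cc1C.F[B-](F)(F)F | intermediate
18 | (2R,3R)-3-(2-bromo-4,6-dimethoxyphenyl)-2-(3,5-dimethoxyphenyl)-3-(4-methoxyphenyl)propanal | COc1ccc([C@H](c2c(OC)cc(OC)cc2Br)[C@@H](C=O)c2cc(OC)cc(OC)c2)cc1 | intermediate
19 | 1-bromo-2-[(1R,2S)-2-(3,5-dimethoxyphenyl)-1-(4-methoxyphenyl)but-3-yn-1-yl]-3,5-dimethoxybenzene | COc1ccc([C@H](c2c(OC)cc(OC)cc2Br)[C@@H](C#C)c2cc(OC)cc(OC)c2)cc1 | intermediate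
20 | (2S,3S)-3-(3,5-dimethoxyphenyl)-5-{(Z)-[(2R,3R)-2-(3,5-dimethoxyphenyl)-4,6-dimethoxy-3-(4-methoxyphenyl)-2,3-dihydro-1H-inden-1-ylidene]methyl}-2-(4-methoxyphenyl)-2,3-dihydro-1-benzofuran | COc1ccc([C@@H]2c3c(OC)cc(OC)cc3/C(=C\c3ccc4c(c3)[C@H](c3cc(OC)cc(OC)c3)[C@@H](c3ccc(OC)cc3)O4)[C@H]2c2cc(OC)cc(OC)c2)cc1 | intermediate
21 | (1Z,2R,3R)-2-(3,5-dihydroxyphenyl)-1-{[(2S,3S)-3-(3,5-dihydroxyphenyl)-2-(4-hydroxyphenyl)-2,3-dihydro-1-benzofuran-5-yl]methylidene}-3-(4-hydroxyphenyl)-2,3-dihydro-1H-indene-4,6-diol | Oc1ccc([C@@H]2c3c(O)cc(O)cc3/C(=C\c3ccc4c(c3)[C@H](c3cc(O)cc(O)c3)[C@@H](c3ccc(O)cc3)O4)[C@H]2c2cc(O)cc(O)c2)cc1 | target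

Total step count: 12. Longest linear sequence: 7 steps (steps 1, 2, 3, 4, 5, 11 and 12); the bromo-alkyne 19 is made in steps 6 to 10 and joins in step 11.

Steps most likely to fail

Step 2 (key step). The migration may go the other way, with the electron-rich anisyl group moving from C2 to C3 to give the isoflavone. The iodane may instead eliminate to the flavone, or acid may open the pyranone and erode the C2 configuration. Fallback: the same C4a shift would be brought about by a Wolff rearrangement instead of an oxidation. It sets out from 3 and comes back at 5. Flavanone 3 would be converted by detrifluoroacetylative diazo transfer (LiN(SiMe3)2, CF3CO2CH2CF3, THF, −78 °C; then MsN3, Et3N, MeCN) into (2R)-6-chloro-3-diazo-2-(4-methoxyphenyl)-2,3-dihydro-4H-chromen-4-one F1, in which C2 keeps its spatial arrangement and only the descriptor changes. Irradiation of this diazo ketone in methanol would contract the ring and give 5 together with its cis isomer methyl (2S,3R)-5-chloro-2-(4-methoxyphenyl)-2,3-dihydro-1-benzofuran-3-carboxylate F2. NaOMe in MeOH would then equilibrate the cis ester at C3′ to the trans ester 5.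

Step 9. Enamine formation from the hindered β,β-diaryl aldehyde may be slow, the catalyst and the resident C3 centre may be mismatched so that facial selectivity at C2 is poor, or the α-aryl aldehyde may epimerise during isolation. Fallback: catalyst control would be given up for a palladium-catalysed enolate arylation with equilibration and separation. It sets out from 14 and comes back at 18. Aldehyde 14 would be arylated with commercial 1-iodo-3,5-dimethoxybenzene (Pd(OAc)2, rac-BINAP, Cs2CO3, 1,4-dioxane, 80 °C), the iodide being chosen so that it reacts before the aryl bromide of 14. Under the basic conditions C2 equilibrates, so 18 would be formed together with its C2 epimer (2S,3R)-3-(2-bromo-4,6-dimethoxyphenyl)-2-(3,5-dimethoxyphenyl)-3-(4-methoxyphenyl)propanal F3. The two diastereomers would be separated by chromatography and the unwanted one returned to the equilibrium with Cs2CO3, so that the material converges on 18.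

Step 11. The aryl bromide may couple with the boronate before the alkyne inserts, the terminal alkyne C–H may be drawn into coupling, or transmetalation at the hindered alkenylpalladium may be slow enough for it to decompose or lose its geometry. Fallback: ring closure and union would be separated and the polarity of the coupling reversed. It sets out from 19 (with 10 as partner, so that step 5 is not needed for this material) and comes back at 20. The same syn carbopalladation of 19 would be terminated with B2pin2 instead of an aryl boronate (Pd(OAc)2, PPh3, KOAc, toluene, 80 °C) to give 2-{(Z)-[(2R,3R)-2-(3,5-dimethoxyphenyl)-4,6-dimethoxy-3-(4-methoxyphenyl)-2,3-dihydro-1H-inden-1-ylidene]methyl}-4,4,5,5-tetramethyl-1,3,2-dioxaborolane F4. This isolable alkenyl boronate would then be coupled with aryl chloride 10 (Pd(OAc)2, SPhos, K3PO4, THF/H2O, 60 °C) to give 20 with the same Z geometry.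

Further compounds
F1 | step 2 | (2R)-6-chloro-3-diazo-2-(4-methoxyphenyl)-2,3-dihydro-4H-chromen-4-one | O=C1C(=[N+]=[N-])[C@@H](c2ccc(OC)cc2)Oc2ccc(Cl)cc12
F2 | step 2 | methyl (2S,3R)-5-chloro-2-(4-methoxyphenyl)-2,3-dihydro-1-benzofuran-3-carboxylate | Clc1ccc2c(c1)[C@@H](C(=O)OC)[C@@H](c1ccc(OC)cc1)O2
F3 | step 9 | (2S,3R)-3-(2-bromo-4,6-dimethoxyphenyl)-2-(3,5-dimethoxyphenyl)-3-(4-methoxyphenyl)propanal | COc1ccc([C@H](c2c(OC)cc(OC)cc2Br)[C@H](C=O)c2cc(OC)cc(OC)c2)cc1
F4 | step 11 | 2-{(Z)-[(2R,3R)-2-(3,5-dimethoxyphenyl)-4,6-dimethoxy-3-(4-methoxyphenyl)-2,3-dihydro-1H-inden-1-ylidene]methyl}-4,4,5,5-tetramethyl-1,3,2-dioxaborolane | COc1ccc([C@@H]2c3c(OC)cc(OC)cc3/C(=C\B3OC(C)(C)C(C)(C)O3)[C@H]2c2cc(OC)cc(OC)c2)cc1
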